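What was charged as starting material stays in the flask as starting material, target, over-reaction product, quenched substrate or self-condensation product, so the percentages asked for are shares of one fixed sum.

in all of them: starting material 20 mM; reagent 22.0 mM; protic impurity 0.400 mM
- grey: time 30 min
- ochre: time 75 min
- amber: time 190 min

    starting material + reagent ⇌ target + released group (K1 = 1.8, k1 = 4.3 M⁻¹ min⁻¹)
    target → over-reaction product (k2 = 0.015 min⁻¹)
    2 starting material → self-condensation product (k3 = 0.47 M⁻¹ min⁻¹)
    starting material + protic impurity → quenched substrate (k4 = 150 M⁻¹ min⁻¹)

1. which of these there is most of at the end, counted by the starting material in it, grey (over-reaction product / starting material / target)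
2. which of these there is most of at the end, counted by the starting material in it, ochre (over-reaction product / starting material / target)
3. which of these there is most of at the end, counted by the starting material in it, amber (over-reaction product / starting material / target)
4. the largest of these amounts at the end, in percent of the starting material charged, grey
5. the largest of these amounts at the end, in percent of the starting material charged, ochre
6. the largest of these amounts at the end, in percent of the starting material charged, amber

- in percentages every species weighs as the starting material in it: one self-condensation product counts as two
- a step written with two of one species runs at k times the square of its concentration and takes two of it each time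
- run time (grey): 30 min

You asked for a quick number and gave a hunch, so here is my own reckoning first. Over-reaction product forms at 0.015 min⁻¹ times [target], so the outflow is first order in that one concentration. The way in runs at 4.3 M⁻¹ min⁻¹ times [reagent], 0.0946 min⁻¹ at the charge, faster than that outflow constant. So I let the reversible step balance and treat starting material plus target as one pool, in which I assume target holds a steady share s; on that assumption the pool drains pseudo-first-order. The forward half-life at the charge, 7.33 min, serves as my lag before draining starts. The protic impurity takes 0.400 mM of starting material, and with starting material held at its charge the impurity's own half-life is 0.231 min, shorter than that lag. At the start the forward step outruns self-condensation 5.03 to one, and I hold that ratio throughout.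

Balance at 1.8 on what the impurity leaves: [target] = 11.9 mM, so s = 60.6 %

Pool: L = 81.8 % of the charge

Drain: D = 0.015 min⁻¹ × s = 0.00908 min⁻¹

Target at time t: s·L·e^(−D(t − lag))

Over-reaction product at time t: L·(1 − e^(−D(t − lag)))

D is the drain constant, the fraction of the pool passing to over-reaction product each minute. It puts target ahead in grey at 40.3 %. In ochre it puts over-reaction product ahead at 37.5 %, and in amber over-reaction product at 66.2 %.

Your forecast names target at 40.5 % for grey, over-reaction product at 37 % for ochre and over-reaction product at 61 % for amber, on the picture that “the equilibrium acts as a reservoir draining slowly”. My amber figure stands above yours.

The simulation gives target at 40.2 % in grey, over-reaction product at 37.8 % in ochre and over-reaction product at 61.4 % in amber. Taking away the passing of target into over-reaction product turns the ochre and amber answers, and amber then keeps 47.7 % of target against 7.37 %. Between the grey and amber readings target falls from 40.2 % to 7.37 %, a read drain of 0.0106 min⁻¹ against D of 0.00908 min⁻¹. For the neighbour flask, amber stopped at 50 min, D gives target 33.6 %, and that flask holds 32.0 %.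

(The numbers come from no measurement, and the outcome is calculated.)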